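**Retrosynthetic overview**

- The route rests on ring C (O1, C2, C3, C4, C4a, C8a). C4 is a benzylic CH2 on C4a of ring A, next to the phenolic oxygen O1 on C8a, which is the imprint of an ortho-quinone methide (C4=C4a–C8a=O1). C3, the only stereocentre, carries ring B as the α-carbon of an arylacetic acid whose carboxyl carbon becomes C2.
- Cutting C3–C4 and the O1–C2 acyl bond gives a ring A 2-(tosylmethyl)phenol (methide precursor) and a ring B arylacetic acid. A chiral isothiourea joins them in a formal [4+2] annulation that builds ring C as a 3-aryl-3,4-dihydrocoumarin and sets C3.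
- The lactone is then reduced to the phenol alcohol and ring C is closed again as the pyran by Mitsunobu O1–C2 etherification; the MOM and TIPS groups are removed last.
- Ring A sulfone: 5-methoxyresorcinol by formylation, 4-O-silylation, reduction and sulfinate exchange. Ring B acid: 2-bromo-5-methoxyphenol by O-(1,1-dimethylpropargyl)ation, semi-hydrogenation, Claisen shift to the carbon between the two oxygens, MOM protection, palladium-catalysed zinc enolate coupling and saponification.
- Ring order: rings A and B come from the starting phenols; ring C is formed in step 11, opened in step 12 and re-formed in step 13.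

Key step: step 11

Remark: the target SMILES encodes 3R; the (R) enantiomer of benzotetramisole is assigned to this configuration from the accepted facial model of isothiouronium enolates (electrophile anti to the catalyst phenyl group), and the mirror-image catalyst is equally accessible should the sense prove opposite.

**Route**

Step 1
Reactants: 1 5-methoxyresorcinol
Product: 3 2,4-dihydroxy-6-methoxybenzaldehyde, via iminium chloride 2 (not isolated)
Conditions: POCl3, DMF, MeCN, 0 °C to rt; then H2O, 50 °C
Reagents that add atoms: N,N-dimethylformamide, CN(C)C=O (formyl carbon); water, O (aldehyde oxygen)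
Why: Vilsmeier–Haack formylation should favour the ring carbon flanked by OH and OMe (two equivalent sites, each para to the other hydroxyl), and hydrolysis of 2 should give the aldehyde, the minor symmetric 2,6-dihydroxy isomer being removed by crystallisation or chromatography.

Step 2
Reactants: 3 2,4-dihydroxy-6-methoxybenzaldehyde
Product: 4 2-hydroxy-6-methoxy-4-[(triisopropylsilyl)oxy]benzaldehyde
Conditions: TIPSCl, imidazole, DMF, 0 °C
Reagents that add atoms: triisopropylsilyl chloride, CC(C)[Si](Cl)(C(C)C)C(C)C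
Why: Chemoselective silylation should occur at the more acidic, unhindered 4-OH, because the 2-OH is hydrogen-bonded to the formyl oxygen and shielded by it.

Step 3
Reactants: 4 2-hydroxy-6-methoxy-4-[(triisopropylsilyl)oxy]benzaldehyde
Product: 5 2-(hydroxymethyl)-3-methoxy-5-[(triisopropylsilyl)oxy]phenol
Conditions: NaBH4, THF/MeOH, 0 °C, short contact, neutral work-up
Reagents that add atoms: none
Why: Borohydride reduction of the aldehyde at low temperature should stop at the salicyl alcohol, which is taken on crude because it ionises easily.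

Step 4
Reactants: 5 2-(hydroxymethyl)-3-methoxy-5-[(triisopropylsilyl)oxy]phenol
Product: 6 3-methoxy-2-[(4-methylbenzenesulfonyl)methyl]-5-[(triisopropylsilyl)oxy]phenol
Conditions: TolSO2Na (excess), AcOH, THF/H2O, rt
Reagents that add atoms: sodium p-toluenesulfinate, Cc1ccc(cc1)S(=O)[O-].[Na+]
Why: Acid-promoted ionisation of the electron-rich benzylic alcohol and capture of the benzylic electrophile at the sulfur of the sulfinate (SN1-type sulfinate alkylation) should give the crystalline, storable sulfone, the aryl silyl ether being stable to acetic acid.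

Step 5
Reactants: 7 2-bromo-5-methoxyphenol; 8 2-methylbut-3-yn-2-ol
Product: 10 1-bromo-4-methoxy-2-[(2-methylbut-3-yn-2-yl)oxy]benzene, via propargylic trifluoroacetate 9 (not isolated)
Conditions: 8, (CF3CO)2O, DBU, MeCN, −5 °C; then 7, DBU, CuCl2·2H2O (0.1 mol%), 0 °C to rt
Reagents that add atoms: none
Why: Copper-catalysed propargylic etherification: the alcohol is activated in the flask as its trifluoroacetate, whose copper acetylide ionises to a stabilised tertiary propargylic electrophile that the phenoxide should capture at oxygen.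

Step 6
Reactants: 10 1-bromo-4-methoxy-2-[(2-methylbut-3-yn-2-yl)oxy]benzene
Product: 11 1-bromo-4-methoxy-2-[(2-methylbut-3-en-2-yl)oxy]benzene
Conditions: H2 (1 atm), Pd/CaCO3 poisoned with Pb(OAc)2 (Lindlar catalyst), quinoline, EtOAc, rt
Reagents that add atoms: none
Why: Lindlar semi-hydrogenation should stop at the terminal alkene, and the poisoned catalyst leaves the aryl bromide untouched.

Step 7
Reactants: 11 1-bromo-4-methoxy-2-[(2-methylbut-3-en-2-yl)oxy]benzene
Product: 13 6-bromo-3-methoxy-2-(3-methylbut-2-en-1-yl)phenol, via bromodienone 12 (not isolated)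
Conditions: PhNEt2, 130 °C
Reagents that add atoms: none
Why: Aromatic Claisen rearrangement: the [3,3] shift should deliver the allyl terminus to the only free ortho carbon (the other is blocked by bromine), turning the 1,1-dimethylallyl ether into the C-prenyl group before tautomerisation to the phenol, while the basic solvent suppresses acid-catalysed chroman formation.

Step 8
Reactants: 13 6-bromo-3-methoxy-2-(3-methylbut-2-en-1-yl)phenol
Product: 14 1-bromo-4-methoxy-2-(methoxymethoxy)-3-(3-methylbut-2-en-1-yl)benzene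
Conditions: NaH, MOMCl, DMF, 0 °C
Reagents that add atoms: chloromethyl methyl ether, COCCl
Why: Williamson-type O-alkylation of the sodium phenoxide with the reactive chloromethyl ether should mask the flanked phenol as an acetal that is stable to organozinc reagents, base and hydride.

Step 9
Reactants: 14 1-bromo-4-methoxy-2-(methoxymethoxy)-3-(3-methylbut-2-en-1-yl)benzene
Product: 15 ethyl 2-[4-methoxy-2-(methoxymethoxy)-3-(3-methylbut-2-en-1-yl)phenyl]acetate
Conditions: BrZnCH2CO2Et (from BrCH2CO2Et, Zn dust, Me3SiCl cat., THF), Pd2(dba)3 (2 mol%), XPhos (8 mol%), THF, 65 °C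
Reagents that add atoms: ethyl bromoacetate, CCOC(=O)CBr (used as its zinc reagent, CCOC(=O)C[Zn]Br)
Why: Negishi-type coupling of a Reformatsky reagent: oxidative addition of the aryl bromide to zerovalent palladium carrying the bulky biaryl phosphine, transmetallation from zinc and reductive elimination should form the aryl–CH2 bond under nearly neutral conditions that spare the acetal and the alkene.

Step 10
Reactants: 15 ethyl 2-[4-methoxy-2-(methoxymethoxy)-3-(3-methylbut-2-en-1-yl)phenyl]acetate
Product: 16 2-[4-methoxy-2-(methoxymethoxy)-3-(3-methylbut-2-en-1-yl)phenyl]acetic acid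
Conditions: LiOH·H2O, THF/MeOH/H2O, rt; then 1 M HCl to pH 3, 0 °C, immediate extraction
Reagents that add atoms: lithium hydroxide, [Li+].[OH-] (hydroxyl oxygen of the acid)
Why: Saponification of the unhindered ethyl ester should be clean, and brief cold acidification liberates the acid without cleaving the aryl acetal.

Step 11
Reactants: 16 2-[4-methoxy-2-(methoxymethoxy)-3-(3-methylbut-2-en-1-yl)phenyl]acetic acid; 6 3-methoxy-2-[(4-methylbenzenesulfonyl)methyl]-5-[(triisopropylsilyl)oxy]phenol
Product: 20 (3R)-5-methoxy-3-[4-methoxy-2-(methoxymethoxy)-3-(3-methylbut-2-en-1-yl)phenyl]-7-[(triisopropylsilyl)oxy]-3,4-dihydro-2H-chromen-2-one, via mixed pivalic anhydride 17 (not isolated), via ammonium enolate 18 (not isolated), via ortho-quinone methide 19 (not isolated)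
Conditions: 16, PivCl, iPr2NEt, CH2Cl2, 0 °C; then (R)-benzotetramisole (10 mol%), 6, Cs2CO3, CH2Cl2, 0 °C to rt
Reagents that add atoms: none
Why: Pivaloyl chloride converts the acid into anhydride 17, which N-acylates the isothiourea, and deprotonation by the amine gives the Z ammonium enolate 18, while Cs2CO3 expels p-toluenesulfinate from 6 to release methide 19 at a low stationary concentration. The enolate carbon (C3) adds to the exocyclic methide carbon (C4) in a Michael addition that rearomatises ring A, and the phenoxide so formed (O1) attacks the acyl ammonium carbon (C2) in a 6-exo-trig acyl substitution that closes ring C as the lactone and releases the catalyst. The closest known reaction type is the chiral isothiourea- or carbene-catalysed formal [4+2] annulation of carboxylic-acid-derived enolates with ortho-quinone methides generated in the flask from 2-(sulfonylmethyl)phenols, which gives 3,4-dihydrocoumarins. C3 is the only new stereocentre and is set by the catalyst: the 1,5 S···O contact holds the enolate coplanar with the bicyclic isothiouronium, the phenyl group at the catalyst stereocentre covers one enolate face, and the methide should add to the open face, which for the (R) catalyst and the Z enolate corresponds to 3R. The step needs enantioface selectivity at C3, C-alkylation of the enolate ahead of methide self-condensation, and survival of the acidic C3–H of the product; the unsubstituted methide carbon creates no second stereocentre, slow release of 19 from the sulfone keeps it dilute beside an excess of 18, and the reaction is stopped once 6 is consumed and filtered cold through silica to protect the configuration.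

Step 12
Reactants: 20 (3R)-5-methoxy-3-[4-methoxy-2-(methoxymethoxy)-3-(3-methylbut-2-en-1-yl)phenyl]-7-[(triisopropylsilyl)oxy]-3,4-dihydro-2H-chromen-2-one
Product: 21 (2R)-3-{2-hydroxy-6-methoxy-4-[(triisopropylsilyl)oxy]phenyl}-2-[4-methoxy-2-(methoxymethoxy)-3-(3-methylbut-2-en-1-yl)phenyl]propan-1-ol
Conditions: LiBH4, THF, 0 °C to rt
Reagents that add atoms: none
Why: Hydride reduction of the aryl ester (lactone) should give the primary alcohol and the ring A phenol; the weakly basic borohydride should carry the stereocentre through unchanged and leaves the silyl ether, the acetal and the alkene intact.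

Step 13
Reactants: 21 (2R)-3-{2-hydroxy-6-methoxy-4-[(triisopropylsilyl)oxy]phenyl}-2-[4-methoxy-2-(methoxymethoxy)-3-(3-methylbut-2-en-1-yl)phenyl]propan-1-ol
Product: 22 (3R)-5-methoxy-3-[4-methoxy-2-(methoxymethoxy)-3-(3-methylbut-2-en-1-yl)phenyl]-7-[(triisopropylsilyl)oxy]-3,4-dihydro-2H-chromene
Conditions: PPh3, DIAD, THF, 0 °C to rt
Reagents that add atoms: none
Why: Mitsunobu etherification: the primary alcohol, activated by the phosphine–azodicarboxylate pair, should be displaced by the only free phenol in a 6-exo-tet closure of ring C, and the stereocentre is retained because it is not the reacting carbon.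

Step 14
Reactants: 22 (3R)-5-methoxy-3-[4-methoxy-2-(methoxymethoxy)-3-(3-methylbut-2-en-1-yl)phenyl]-7-[(triisopropylsilyl)oxy]-3,4-dihydro-2H-chromene
Product: 23 3-methoxy-6-{(3R)-5-methoxy-7-[(triisopropylsilyl)oxy]-3,4-dihydro-2H-chromen-3-yl}-2-(3-methylbut-2-en-1-yl)phenol
Conditions: 2 M HCl (aq), MeOH/THF, 40 °C, stopped at full conversion
Reagents that add atoms: none
Why: Acid-catalysed transacetalisation in methanol should cleave the aryl methoxymethyl ether under conditions in common use for ortho-prenyl phenols, with the silyl ether still damping the nucleophilicity of ring A; any material that also loses the silyl group is already the target and is carried on.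

Step 15
Reactants: 23 3-methoxy-6-{(3R)-5-methoxy-7-[(triisopropylsilyl)oxy]-3,4-dihydro-2H-chromen-3-yl}-2-(3-methylbut-2-en-1-yl)phenol
Product: 24 (3R)-3-[2-hydroxy-4-methoxy-3-(3-methylbut-2-en-1-yl)phenyl]-5-methoxy-3,4-dihydro-2H-chromen-7-ol (CNP0119532.1)
Conditions: Bu4NF, AcOH, THF, 0 °C
Reagents that add atoms: none
Why: Fluoride desilylation of the aryl silyl ether, buffered with acetic acid to keep the electron-rich phenols from oxidising, should release the 7-OH and give the target with C3 untouched.

**Compound list**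

1 | 5-methoxyresorcinol | COc1cc(O)cc(O)c1 | starting material
2 | N-[(2,4-dihydroxy-6-methoxyphenyl)methylidene]-N-methylmethanaminium chloride | C[N+](C)=Cc1c(O)cc(O)cc1OC.[Cl-] | intermediate (not isolated)
3 | 2,4-dihydroxy-6-methoxybenzaldehyde | COc1cc(O)cc(O)c1C=O | intermediate
4 | 2-hydroxy-6-methoxy-4-[(triisopropylsilyl)oxy]benzaldehyde | COc1cc(O[Si](C(C)C)(C(C)C)C(C)C)cc(O)c1C=O | intermediate
5 | 2-(hydroxymethyl)-3-methoxy-5-[(triisopropylsilyl)oxy]phenol | COc1cc(O[Si](C(C)C)(C(C)C)C(C)C)cc(O)c1CO | intermediate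
6 | 3-methoxy-2-[(4-methylbenzenesulfonyl)methyl]-5-[(triisopropylsilyl)oxy]phenol | COc1cc(O[Si](C(C)C)(C(C)C)C(C)C)cc(O)c1CS(=O)(=O)c1ccc(C)cc1 | intermediate
7 | 2-bromo-5-methoxyphenol | COc1ccc(Br)c(O)c1 | starting material
8 | 2-methylbut-3-yn-2-ol | CC(C)(O)C#C | starting material
9 | 2-methylbut-3-yn-2-yl trifluoroacetate | CC(C)(OC(=O)C(F)(F)F)C#C | intermediate (not isolated)
10 | 1-bromo-4-methoxy-2-[(2-methylbut-3-yn-2-yl)oxy]benzene | COc1ccc(Br)c(OC(C)(C)C#C)c1 | intermediate
11 | 1-bromo-4-methoxy-2-[(2-methylbut-3-en-2-yl)oxy]benzene | COc1ccc(Br)c(OC(C)(C)C=C)c1 | intermediate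
12 | 2-bromo-5-methoxy-6-(3-methylbut-2-en-1-yl)cyclohexa-2,4-dien-1-one | COC1=CC=C(Br)C(=O)C1CC=C(C)C | intermediate (not isolated)
13 | 6-bromo-3-methoxy-2-(3-methylbut-2-en-1-yl)phenol | COc1ccc(Br)c(O)c1CC=C(C)C | intermediate
14 | 1-bromo-4-methoxy-2-(methoxymethoxy)-3-(3-methylbut-2-en-1-yl)benzene | COCOc1c(Br)ccc(OC)c1CC=C(C)C | intermediate
15 | ethyl 2-[4-methoxy-2-(methoxymethoxy)-3-(3-methylbut-2-en-1-yl)phenyl]acetate | CCOC(=O)Cc1ccc(OC)c(CC=C(C)C)c1OCOC | intermediate
16 | 2-[4-methoxy-2-(methoxymethoxy)-3-(3-methylbut-2-en-1-yl)phenyl]acetic acid | OC(=O)Cc1ccc(OC)c(CC=C(C)C)c1OCOC | intermediate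
17 | 2-[4-methoxy-2-(methoxymethoxy)-3-(3-methylbut-2-en-1-yl)phenyl]acetic pivalic anhydride | CC(C)(C)C(=O)OC(=O)Cc1ccc(OC)c(CC=C(C)C)c1OCOC | intermediate (not isolated)
18 | (Z)-2-[4-methoxy-2-(methoxymethoxy)-3-(3-methylbut-2-en-1-yl)phenyl]-1-[(2R)-2-phenyl-2,3-dihydroimidazo[2,1-b][1,3]benzothiazol-1-ium-1-yl]ethen-1-olate (Z ammonium enolate on (R)-benzotetramisole) | [O-]/C(=C\c1ccc(OC)c(CC=C(C)C)c1OCOC)[N+]1=C2Sc3ccccc3N2C[C@H]1c1ccccc1 | intermediate (not isolated)
19 | 5-methoxy-6-methylidene-3-[(triisopropylsilyl)oxy]cyclohexa-2,4-dien-1-one (ring A ortho-quinone methide) | C=C1C(=O)C=C(O[Si](C(C)C)(C(C)C)C(C)C)C=C1OC | intermediate (not isolated)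
20 | (3R)-5-methoxy-3-[4-methoxy-2-(methoxymethoxy)-3-(3-methylbut-2-en-1-yl)phenyl]-7-[(triisopropylsilyl)oxy]-3,4-dihydro-2H-chromen-2-one | COc1cc(O[Si](C(C)C)(C(C)C)C(C)C)cc2c1C[C@H](c1ccc(OC)c(CC=C(C)C)c1OCOC)C(=O)O2 | intermediate
21 | (2R)-3-{2-hydroxy-6-methoxy-4-[(triisopropylsilyl)oxy]phenyl}-2-[4-methoxy-2-(methoxymethoxy)-3-(3-methylbut-2-en-1-yl)phenyl]propan-1-ol | COc1cc(O[Si](C(C)C)(C(C)C)C(C)C)cc(O)c1C[C@H](c1ccc(OC)c(CC=C(C)C)c1OCOC)CO | intermediate
22 | (3R)-5-methoxy-3-[4-methoxy-2-(methoxymethoxy)-3-(3-methylbut-2-en-1-yl)phenyl]-7-[(triisopropylsilyl)oxy]-3,4-dihydro-2H-chromene | COc1cc(O[Si](C(C)C)(C(C)C)C(C)C)cc2c1C[C@H](c1ccc(OC)c(CC=C(C)C)c1OCOC)CO2 | intermediate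
23 | 3-methoxy-6-{(3R)-5-methoxy-7-[(triisopropylsilyl)oxy]-3,4-dihydro-2H-chromen-3-yl}-2-(3-methylbut-2-en-1-yl)phenol | COc1cc(O[Si](C(C)C)(C(C)C)C(C)C)cc2c1C[C@H](c1ccc(OC)c(CC=C(C)C)c1O)CO2 | intermediate
24 | (3R)-3-[2-hydroxy-4-methoxy-3-(3-methylbut-2-en-1-yl)phenyl]-5-methoxy-3,4-dihydro-2H-chromen-7-ol | COc1cc(O)cc2c1C[C@H](c1ccc(OC)c(CC=C(C)C)c1O)CO2 | target

**Step count**

Total steps: 15. Longest linear sequence: 11 steps (steps 5 to 15, from 7); the ring A branch (steps 1 to 4) joins at step 11.

**Steps most likely to fail**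

1. Step 11. The methide may self-condense faster than the ortho-substituted enolate captures it. Facial discrimination may be incomplete. The acidic C3–H of the lactone may epimerise under the carbonate, and the phenol of 6 may be O-acylated by the anhydride.

   The fallback replaces catalysis by an auxiliary-controlled alkylation; it sets out from acid 16 and aldehyde 4 and returns at phenol alcohol 21. Acid 16 would be activated (PivCl, Et3N, THF, −20 °C) and joined to lithiated (R)-4-benzyl-1,3-oxazolidin-2-one to give (4R)-4-benzyl-3-{[4-methoxy-2-(methoxymethoxy)-3-(3-methylbut-2-en-1-yl)phenyl]acetyl}-1,3-oxazolidin-2-one F1. Aldehyde 4 would be O-allylated (allyl bromide, K2CO3, acetone) to 2-(allyloxy)-6-methoxy-4-[(triisopropylsilyl)oxy]benzaldehyde F2. Reduction (NaBH4, MeOH, 0 °C) would give {2-(allyloxy)-6-methoxy-4-[(triisopropylsilyl)oxy]phenyl}methanol F3. PBr3 (Et2O, −20 °C) would convert this into 2-(allyloxy)-1-(bromomethyl)-6-methoxy-4-[(triisopropylsilyl)oxy]benzene F4, which is used at once.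

   Evans alkylation of the sodium enolate of F1 (NaN(SiMe3)2, THF, −78 °C) with F4 should take place on the face away from the auxiliary benzyl group and give the (2R) imide, (4R)-4-benzyl-3-[(2R)-3-{2-(allyloxy)-6-methoxy-4-[(triisopropylsilyl)oxy]phenyl}-2-[4-methoxy-2-(methoxymethoxy)-3-(3-methylbut-2-en-1-yl)phenyl]propanoyl]-1,3-oxazolidin-2-one F5. LiBH4 (THF/MeOH, 0 °C) would release the auxiliary and give (2R)-3-{2-(allyloxy)-6-methoxy-4-[(triisopropylsilyl)oxy]phenyl}-2-[4-methoxy-2-(methoxymethoxy)-3-(3-methylbut-2-en-1-yl)phenyl]propan-1-ol F6. Deallylation (Pd(PPh3)4, morpholine, THF, rt) would then give 21.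

2. Step 4 (with the fragile alcohol of step 3). The very electron-rich salicyl alcohol may ionise and alkylate another arene (oligomerisation) before the sulfinate captures it, and borohydride may over-reduce the aldehyde to the methyl compound.

   The fallback avoids the benzylic alcohol; it sets out from aldehyde 4 and returns at sulfone 6. Reductive amination (Me2NH, NaBH(OAc)3, 1,2-dichloroethane, rt) would give the Mannich base 2-[(dimethylamino)methyl]-3-methoxy-5-[(triisopropylsilyl)oxy]phenol F7. Quaternisation (MeI, MeCN, rt) would give {2-hydroxy-6-methoxy-4-[(triisopropylsilyl)oxy]benzyl}trimethylammonium iodide F8. Warming with TolSO2Na (DMF, 60 °C) should expel trimethylamine, and the sulfinate should capture methide 19 at sulfur to give 6 under non-acidic conditions.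

3. Step 14. Under protic acid the freed 2'-hydroxyl may add across the neighbouring prenyl double bond (closure to a 2,2-dimethylchroman). The alkene may be hydrated, or the released formaldehyde equivalent may be re-captured by ring A.

   The fallback avoids protic acid and merges the last two deprotections; it sets out from 22 and returns at target 24. Buffered silyl-transfer cleavage of the aryl acetal (Me3SiOTf, 2,2'-bipyridyl, CH2Cl2, 0 °C) should give the aryl trimethylsilyl ether, (3R)-5-methoxy-3-[4-methoxy-3-(3-methylbut-2-en-1-yl)-2-(trimethylsilyloxy)phenyl]-7-[(triisopropylsilyl)oxy]-3,4-dihydro-2H-chromene F9. Bu4NF/AcOH (THF, 0 °C) would then remove both silyl groups to give 24.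

**Further compounds**

F1 | step 11 | (4R)-4-benzyl-3-{[4-methoxy-2-(methoxymethoxy)-3-(3-methylbut-2-en-1-yl)phenyl]acetyl}-1,3-oxazolidin-2-one | O=C1OC[C@@H](Cc2ccccc2)N1C(=O)Cc1ccc(OC)c(CC=C(C)C)c1OCOC
F2 | step 11 | 2-(allyloxy)-6-methoxy-4-[(triisopropylsilyl)oxy]benzaldehyde | C=CCOc1cc(O[Si](C(C)C)(C(C)C)C(C)C)cc(OC)c1C=O
F3 | step 11 | {2-(allyloxy)-6-methoxy-4-[(triisopropylsilyl)oxy]phenyl}methanol | C=CCOc1cc(O[Si](C(C)C)(C(C)C)C(C)C)cc(OC)c1CO
F4 | step 11 | 2-(allyloxy)-1-(bromomethyl)-6-methoxy-4-[(triisopropylsilyl)oxy]benzene | C=CCOc1cc(O[Si](C(C)C)(C(C)C)C(C)C)cc(OC)c1CBr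
F5 | step 11 | (4R)-4-benzyl-3-[(2R)-3-{2-(allyloxy)-6-methoxy-4-[(triisopropylsilyl)oxy]phenyl}-2-[4-methoxy-2-(methoxymethoxy)-3-(3-methylbut-2-en-1-yl)phenyl]propanoyl]-1,3-oxazolidin-2-one | C=CCOc1cc(O[Si](C(C)C)(C(C)C)C(C)C)cc(OC)c1C[C@H](c1ccc(OC)c(CC=C(C)C)c1OCOC)C(=O)N1C(=O)OC[C@H]1Cc1ccccc1
F6 | step 11 | (2R)-3-{2-(allyloxy)-6-methoxy-4-[(triisopropylsilyl)oxy]phenyl}-2-[4-methoxy-2-(methoxymethoxy)-3-(3-methylbut-2-en-1-yl)phenyl]propan-1-ol | C=CCOc1cc(O[Si](C(C)C)(C(C)C)C(C)C)cc(OC)c1C[C@H](c1ccc(OC)c(CC=C(C)C)c1OCOC)CO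
F7 | step 4 | 2-[(dimethylamino)methyl]-3-methoxy-5-[(triisopropylsilyl)oxy]phenol | CN(C)Cc1c(O)cc(O[Si](C(C)C)(C(C)C)C(C)C)cc1OC
F8 | step 4 | {2-hydroxy-6-methoxy-4-[(triisopropylsilyl)oxy]benzyl}trimethylammonium iodide | C[N+](C)(C)Cc1c(O)cc(O[Si](C(C)C)(C(C)C)C(C)C)cc1OC.[I-]
F9 | step 14 | (3R)-5-methoxy-3-[4-methoxy-3-(3-methylbut-2-en-1-yl)-2-(trimethylsilyloxy)phenyl]-7-[(triisopropylsilyl)oxy]-3,4-dihydro-2H-chromene | COc1cc(O[Si](C(C)C)(C(C)C)C(C)C)cc2c1C[C@H](c1ccc(OC)c(CC=C(C)C)c1O[Si](C)(C)C)CO2
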